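The data are calculated on assumed constants; scatter was added.

In a one-step world, target made early in a run grows in proportion to each charge, so early on its percent of the substrate charged ignores the substrate charge. Here is what stands on the bench.

| flask | substrate | partner | capture agent | free catalyst | impurity | remark | time |
|---|---|---|---|---|---|---|---|
| Thursday's | 0.56 mM | 1 mM | 0.040 mM | 7 µM | 1.8 µM | run made earlier |  |
| Tuesday's | 1.1 mM | 1 mM | 0.040 mM | 7 µM | 1.8 µM | run made earlier |  |
| Monday's | 2.3 mM | 1 mM | 0.040 mM | 7 µM | 1.8 µM | run made earlier |  |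
| Sunday's | 2 mM | 0.35 mM | 0.040 mM | 7 µM | 1.8 µM | run made earlier |  |
| ash | 0.60 mM | 0.250 mM | 0.0400 mM | 15 µM | 1.8 µM |  | 3.0 min |
| oak | 2.0 mM | 1.00 mM | 0.0400 mM | 7.0 µM | 1.8 µM |  | 3.0 min |

| run | time / min | target / % | substrate / % |
|---|---|---|---|
| Thursday's | 0.667 | 6.4 | 93.6 |
| Thursday's | 1.33 | 11.1 | 88.8 |
| Thursday's | 2.00 | 14.8 | 84.5 |
| Thursday's | 2.50 | 18.0 | 82.2 |
| Thursday's | 3.00 | 20.5 | 78.9 |
| Tuesday's | 0.250 | 2.1 | 97.2 |
| Tuesday's | 0.417 | 3.0 | 96.7 |
| Tuesday's | 0.833 | 7.0 | 92.9 |
| Tuesday's | 1.50 | 10.4 | 90.6 |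
| Tuesday's | 3.00 | 15.4 | 83.8 |
| Monday's | 0.250 | 2.2 | 98.4 |
| Monday's | 0.417 | 3.4 | 96.5 |
| Monday's | 0.833 | 4.9 | 94.8 |
| Monday's | 1.50 | 7.8 | 92.1 |
| Monday's | 3.00 | 10.8 | 89.6 |
| Sunday's | 0.250 | 0.5 | 98.9 |
| Sunday's | 0.833 | 1.4 | 98.1 |
| Sunday's | 1.33 | 2.7 | 96.2 |
| Sunday's | 2.00 | 3.5 | 95.8 |
| Sunday's | 3.00 | 4.5 | 96.0 |

(scatter of a reading: 0.5 percentage points)

- no earlier run changes the charge of free catalyst; that part of a forecast is a guess

* which of the two ends with the higher amount of target, in percent of the substrate charged ("neither" if they lie within 2 percentage points) (ash / oak / neither)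
* target at the end, in percent of the substrate charged, ash
* target at the end, in percent of the substrate charged, oak

Scale Thursday's 20.5% by the partner and catalyst ratios, and this rule of thumb gives ash 11.0%. The border shows in a ratio. Monday's run holds 4.11 times Thursday's substrate, yet ends at 10.8%, lower than Thursday's.

Monday's curve looks like a first-order approach to a ceiling. Its first 1.50 min gives 7.8%, and its second gives 3 percentage points. That is a rate constant, the clock, of 0.637 min⁻¹, and a ceiling of 0.292 mM.

I guess that impurity removes its own amount of catalyst, leaving 5.20 µM. I also assume the ceiling scales with working catalyst and partner, and the clock with substrate. The reach is then the target one working catalyst makes per mM of partner, a turnover number: 56.1 mM⁻¹. It is a reading and carries the scatter.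

Target is the ceiling times one minus exp(−clock × time). This gives Thursday 19.4% against 20.5%, and Sunday 4.13% against 4.5%.

For ash I get 12.1%, and for oak 11.8%. Go round once more: if each target takes one partner, ash's target has used 29.1% of its partner, close to Monday's 24.8%. Monday's ceiling was read from a run with that loss of partner in it, so I keep the number and call it neither.

The forecast said oak, with 7.5% for ash and 11.6% for oak, reading “target inhibition, perhaps delayed by the capture agent”.

The flask gives neither: ash 12.1%, oak 11.3%. At 3.00 min, oak's catalyst charge stands at 57.4% trapped intermediate, 25.7% spent catalyst, 14.3% free catalyst, 1.89% catalyst intermediate A and 0.708% catalyst intermediate B.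

    free catalyst + impurity → spent catalyst (k = 2.60 × 10⁵ L mol⁻¹ s⁻¹)
    partner + catalyst intermediate A ⇌ catalyst intermediate B (K = 1600 L mol⁻¹, k = 6600 L mol⁻¹ s⁻¹)
    catalyst intermediate A + capture agent → trapped intermediate (k = 1900 L mol⁻¹ s⁻¹)
    substrate + free catalyst ⇌ catalyst intermediate A (K = 76.0 L mol⁻¹, k = 16000 L mol⁻¹ s⁻¹)
    catalyst intermediate B → free catalyst + target (k = 9.50 s⁻¹)

Oak's ceiling from the reach is 14.6%, and oak reaches 14.3% at 30.0 min.

A neighbouring flask is oak with 0.010 mM of capture agent. If the reach rises and the clock slows by the ratio 4.00, which no run tested, the reckoning gives 19.8%. That is 39.6% of its partner, past Monday's share. The computed flask gives 16.8%, with 66% of its partner left.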